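## Retrosynthetic overview
1. Disconnect C12–C13 by an Evans syn-aldol. This gives decalin aldehyde **13** and the (R)-oxazolidinone acyl fragment **16**. The succinimide ring is closed last from an acid and a primary amide, with C12–OH carried as its TBS ether.
2. Aldehyde **13** comes from C11→C12 homologation of a C9 ester. The C6 ketone and C12 aldehyde are unmasked together from two enol ethers.
3. Ring B (quaternary C10, C8=CH2, C9, C6 as enol ether) is built onto ring A by a Lewis-acid formal [4+2] of 2-methoxydiene **7** with methyl allenoate **8**.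
4. Diene **7** comes from the Knoevenagel ring-A ester **3**: CBS reduction sets C2, Appel inversion gives 2α-Cl, and Petasis methylenation gives the diene. Ring A forms first (step 1), ring B second (step 6), and the succinimide last (step 16).

Assumptions (one line each):
- The Knoevenagel product has the ester on C5 between C4 and C10.
- The annulation occurs anti to the axial C4 methyl, with the C10 epimer separable.
- C9 equilibrates to the equatorial isomer at aldehyde **11**.
- C5 equilibrates to the trans (5α-H) ketone on hydrolysis.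

## Route

**Step 1**
Reactants: **1** methyl acetoacetate; **2** mesityl oxide
Product: **3** methyl 2,6,6-trimethyl-4-oxocyclohex-2-ene-1-carboxylate (racemic at C1)
Conditions: NaOMe (1.1 equiv), MeOH, reflux
Reagents that add atoms: none
Why: Michael addition of the acetoacetate carbon to the β,β-dimethyl enone, then intramolecular aldol condensation, builds ring A with C4 gem-dimethyl, C10 methyl and the C2 ketone (Knoevenagel/Michael–aldol). The labile C1 stereocentre is destroyed in step 3.

**Step 2**
Reactants: **3**
Product: **4** methyl (4R)-4-hydroxy-2,6,6-trimethylcyclohex-2-ene-1-carboxylate (C1 epimer mixture)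
Conditions: (S)-Me-CBS (10 mol %), BH3·SMe2, THF, –20 °C (use the (R)-catalyst if the (4S)-alcohol is obtained)
Reagents that add atoms: none
Why: Corey–Bakshi–Shibata reduction differentiates the enone faces, setting the C2 stereocentre. The C1 stereocentre is irrelevant because it is lost in step 3.

**Step 3**
Reactants: **4**
Product: **5** methyl (4S)-4-hydroxy-2,6,6-trimethylcyclohex-1-ene-1-carboxylate
Conditions: DBU (2 equiv), PhMe, 110 °C
Reagents that add atoms: none
Why: Base-mediated deconjugative isomerisation via the dienolate gives the tetrasubstituted Δ5(10) alkene needed for the diene. It also removes the C1 stereocentre and moves the C2–OH from allylic to homoallylic.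

**Step 4**
Reactants: **5**
Product: **6** methyl (4R)-4-chloro-2,6,6-trimethylcyclohex-1-ene-1-carboxylate
Conditions: PPh3, NCS, THF, 0 °C → rt
Reagents that add atoms: N-chlorosuccinimide, O=C1CCC(=O)N1Cl (supplies Cl)
Why: Appel-type SN2 substitution inverts C2, converting the alcohol into the 2α-chloride (equatorial in the final trans-decalin). Ionisation is avoided because the OH is now homoallylic.

**Step 5**
Reactants: **6**
Product: **7** (4R)-4-chloro-1-(1-methoxyethenyl)-2,6,6-trimethylcyclohex-1-ene
Conditions: Cp2TiMe2 (2.5 equiv), PhMe/THF, 70 °C, dark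
Reagents that add atoms: dimethyltitanocene, C[Ti](C)(C1C=CC=C1)C1C=CC=C1 (supplies the =CH2 carbon, C7)
Why: Petasis carbonyl methylenation converts the ester into a methyl enol ether and leaves the C–Cl bond and ring alkene untouched. This gives the electron-rich 2-methoxydiene.

**Step 6**
Reactants: **7** diene; **8** methyl buta-2,3-dienoate
Product: **9** decalin ester (labdane numbering): 2α-Cl, 4,4,10β-trimethyl, Δ5-6-OMe enol ether, 8(17)-methylene, C9–C11 methyl ester
Conditions: **8** (3 equiv), Me2AlCl (1.2 equiv), CH2Cl2, –78 → 0 °C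
Reagents that add atoms: none (**8** is a reactant)
Why: Lewis-acid formal Diels–Alder, run stepwise as Mukaiyama–Michael then Michael. The nucleophilic enol-ether CH2 (C7) attacks the allenoate β-carbon (C8), and the aluminium enolate (C9) then closes onto C10. In the half-chair with Cl equatorial, the axial C4 methyl blocks the β face, so closure occurs from α and places the C10 methyl β. The C8 exocyclic methylene is retained.

**Step 7**
Reactants: **9**
Product: **10** C11 primary alcohol (same decalin)
Conditions: DIBAL-H (3 equiv), CH2Cl2, –78 → 0 °C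
Reagents that add atoms: none
Why: Hydride reduction of the ester. The enol ether, alkene and secondary chloride survive, and the masked C6 ketone cannot be reduced.

**Step 8**
Reactants: **10**
Product: **11** C11 aldehyde
Conditions: (COCl)2, DMSO, Et3N, CH2Cl2, –78 → 0 °C
Reagents that add atoms: none
Why: Swern oxidation. The aldehyde is α-branched at C9, so Et3N equilibrates C9 to the equatorial (9α-H, natural) isomer.

**Step 9**
Reactants: **11**
Product: **12** C12 methyl enol ether (E/Z)
Conditions: [Ph3PCH2OMe]Cl, NaHMDS, THF, 0 °C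
Reagents that add atoms: methoxymethylenetriphenylphosphorane, COC=P(C1=CC=CC=C1)(C1=CC=CC=C1)C1=CC=CC=C1 (supplies C12 and OMe)
Why: Wittig one-carbon homologation gives the C11→C12 extension as a masked aldehyde.

**Step 10**
Reactants: **12**
Product: **13** 2α-chloro-6-oxo-13,14,15,16-tetranorlabd-8(17)-en-12-al (5α,9α,10β)
Conditions: 2 M HCl, THF, 25 °C
Reagents that add atoms: water, O (oxygen of the aldehyde and of the C6 ketone)
Why: Hydrolysis of both enol ethers. Protonation at C7 of the 6-methoxydiene gives the β,γ-unsaturated C6 ketone, and C5 (α to the ketone) settles trans (5α-H).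

**Step 11**
Reactants: **14** succinic anhydride
Product: **15** 4-[(4R)-4-benzyl-2-oxooxazolidin-3-yl]-4-oxobutanoic acid
Conditions: (R)-4-benzyloxazolidin-2-one, n-BuLi, THF, –78 °C, then **14**
Reagents that add atoms: (R)-4-benzyloxazolidin-2-one (chiral auxiliary), O=C1N[C@H](Cc2ccccc2)CO1
Why: N-acylation of the lithiated auxiliary by anhydride ring-opening installs the Evans acyl unit with a free carboxylic acid.

**Step 12**
Reactants: **15**
Product: **16** 4-[(4R)-4-benzyl-2-oxooxazolidin-3-yl]-4-oxobutanamide
Conditions: EDC·HCl, HOBt, NH4Cl, iPr2NEt, DMF, 0 °C → rt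
Reagents that add atoms: ammonium chloride, N (supplies NH2)
Why: Carbodiimide amide coupling gives the primary amide that will later close the imide.

**Step 13**
Reactants: **13** aldehyde; **16** acyl oxazolidinone
Product: **17** syn-aldol adduct with C12 (S) and C13 (R)
Conditions: **16**, Bu2BOTf (2.2 equiv), iPr2NEt (2.4 equiv), CH2Cl2, –78 → 0 °C; then **13**, –78 → 0 °C; H2O2/pH 7 buffer/MeOH work-up
Reagents that add atoms: none
Why: Evans boron-enolate aldol. A Z-enolate reacts through a Zimmerman–Traxler chair with the aldehyde approaching anti to the benzyl group of the (R)-auxiliary, giving the syn (12S,13R) stereocentres.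

**Step 14**
Reactants: **17**
Product: **18** C12-OTBS ether
Conditions: TBSOTf, 2,6-lutidine, CH2Cl2, –78 °C
Reagents that add atoms: tert-butyldimethylsilyl triflate, CC(C)(C)[Si](C)(C)OS(=O)(=O)C(F)(F)F (supplies TBS)
Why: Silylation prevents β-lactonisation and retro-aldol in the next steps.

**Step 15**
Reactants: **18**
Product: **19** carboxylic acid (C16 acid, C15 primary amide, TBS ether); the auxiliary is recovered
Conditions: LiOH, H2O2, THF/H2O, 0 °C
Reagents that add atoms: hydrogen peroxide, OO (oxygen of the acid OH)
Why: LiOOH attacks the exocyclic acyl carbonyl selectively, so the C13 centre is untouched.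

**Step 16**
Reactants: **19**
Product: **20** TBS-protected imide
Conditions: CDI (2 equiv), THF, 60 °C
Reagents that add atoms: none
Why: Acyl-imidazolide formation followed by 5-exo attack of the primary amide nitrogen closes the succinimide. The resulting acidic imide NH protects C13 from epimerisation.

**Step 17**
Reactants: **20**
Product: **21** haterumaimide G
Conditions: HF·pyridine, pyridine/THF, 0 °C → rt
Reagents that add atoms: none
Why: Mild fluoride cleavage of the secondary TBS ether leaves the β-hydroxy imide, the β,γ-enone and the C–Cl bond intact.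

## Compound list
1 | methyl acetoacetate | CC(=O)CC(=O)OC | starting material
2 | mesityl oxide | CC(=O)C=C(C)C | starting material
3 | methyl 2,6,6-trimethyl-4-oxocyclohex-2-ene-1-carboxylate | COC(=O)C1C(C)=CC(=O)CC1(C)C | intermediate
4 | methyl (4R)-4-hydroxy-2,6,6-trimethylcyclohex-2-ene-1-carboxylate | COC(=O)C1C(C)=C[C@H](O)CC1(C)C | intermediate
5 | methyl (4S)-4-hydroxy-2,6,6-trimethylcyclohex-1-ene-1-carboxylate | COC(=O)C1=C(C)C[C@H](O)CC1(C)C | intermediate
6 | methyl (4R)-4-chloro-2,6,6-trimethylcyclohex-1-ene-1-carboxylate | COC(=O)C1=C(C)C[C@@H](Cl)CC1(C)C | intermediate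
7 | (4R)-4-chloro-1-(1-methoxyethenyl)-2,6,6-trimethylcyclohex-1-ene | C=C(OC)C1=C(C)C[C@@H](Cl)CC1(C)C | intermediate
8 | methyl buta-2,3-dienoate | C=C=CC(=O)OC | starting material
9 | decalin C11 methyl ester, 2α-Cl, 6-OMe Δ5 enol ether, 8(17)-methylene, 10β-Me | COC(=O)[C@H]1C(=C)CC(OC)=C2C(C)(C)C[C@H](Cl)C[C@]12C | intermediate
10 | C11 primary alcohol | OC[C@H]1C(=C)CC(OC)=C2C(C)(C)C[C@H](Cl)C[C@]12C | intermediate
11 | C11 aldehyde | O=C[C@H]1C(=C)CC(OC)=C2C(C)(C)C[C@H](Cl)C[C@]12C | intermediate
12 | C12 methyl enol ether | COC=C[C@H]1C(=C)CC(OC)=C2C(C)(C)C[C@H](Cl)C[C@]12C | intermediate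
13 | 2α-chloro-6-oxo-13,14,15,16-tetranorlabd-8(17)-en-12-al | C=C1CC(=O)[C@H]2C(C)(C)C[C@H](Cl)C[C@]2(C)[C@H]1CC=O | intermediate
14 | succinic anhydride | O=C1CCC(=O)O1 | starting material
15 | 4-[(4R)-4-benzyl-2-oxooxazolidin-3-yl]-4-oxobutanoic acid | OC(=O)CCC(=O)N1[C@H](Cc2ccccc2)COC1=O | intermediate
16 | 4-[(4R)-4-benzyl-2-oxooxazolidin-3-yl]-4-oxobutanamide | NC(=O)CCC(=O)N1[C@H](Cc2ccccc2)COC1=O | intermediate
17 | syn-aldol adduct (12S,13R) | C=C1CC(=O)[C@H]2C(C)(C)C[C@H](Cl)C[C@]2(C)[C@H]1C[C@H](O)[C@@H](CC(N)=O)C(=O)N1[C@H](Cc2ccccc2)COC1=O | intermediate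
18 | C12-OTBS ether of 17 | C=C1CC(=O)[C@H]2C(C)(C)C[C@H](Cl)C[C@]2(C)[C@H]1C[C@H](O[Si](C)(C)C(C)(C)C)[C@@H](CC(N)=O)C(=O)N1[C@H](Cc2ccccc2)COC1=O | intermediate
19 | C16 acid, C15 amide, TBS ether | C=C1CC(=O)[C@H]2C(C)(C)C[C@H](Cl)C[C@]2(C)[C@H]1C[C@H](O[Si](C)(C)C(C)(C)C)[C@@H](CC(N)=O)C(=O)O | intermediate
20 | TBS-protected haterumaimide G | C=C1CC(=O)[C@H]2C(C)(C)C[C@H](Cl)C[C@]2(C)[C@H]1C[C@H](O[Si](C)(C)C(C)(C)C)[C@H]1CC(=O)NC1=O | intermediate
21 | haterumaimide G | C=C1CC(=O)[C@H]2C(C)(C)C[C@H](Cl)C[C@]2(C)[C@H]1C[C@H](O)[C@H]1CC(=O)NC1=O | target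

## Totals
Total steps: 17. Longest linear sequence: 15 (steps 1–10, then 13–17).

## Three steps most likely to fail
1. **Step 6 (hindered formal [4+2]; C10 facial selectivity).** Fallback: change the strategy for ring B to a base-mediated Michael–aldol annulation of methyl acetoacetate onto an acyclic β,β-disubstituted enone. Ring A is then closed by intramolecular Michael addition, and the racemate is resolved through the C9 acid.
2. **Step 3 (DBU isomerisation to the tetrasubstituted Δ5(10) ester).** The equilibrium may favour the starting Δ1(10) isomer. Fallback: skip isomerisation and make the Δ5(10) ester directly by Pd-catalysed methoxycarbonylation of the enol triflate of (R)-4-chloro-2,2,6-trimethylcyclohexanone.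
3. **Step 13 (aldol with a primary-amide acyl chain, a hindered aldehyde and an enolisable β,γ-ketone).** Fallback: carry C15 as an allyl ester, so the imide is built after auxiliary removal by Pd deallylation, amidation and cyclisation, with the ketone left untouched during the aldol.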